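**Retrosynthetic overview**

1. Chain numbering used here, from the free NH2: N1, C2–C4, N5 (tertiary amide), C6–C9, N10 (secondary amine), C11–C13, N14 (secondary amide). Target 18 comes from 17 by one global hydrogenolysis of four aryl benzyl ethers and two N-Cbz groups.
2. 17 comes from 9 + 16 by forming C7–C8, the central CH2–CH2 bond of the N5–(CH2)4–N10 unit, in a nickel-electrocatalytic doubly decarboxylative coupling of two N-acyloxyphthalimides.
3. Enabling feature: N5 and N10 each carry a CH2–CH2 arm that ends at this bond, so each half is a decarboxylated N,N-disubstituted β-alanine (N–CH2–CH2–CO2H). 9 and 16 are constitutional isomers in which only Cbz and the arylpropanoyl group have changed places.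
4. 9 and 16 come from aza-Michael addition of a mono-functionalised propane-1,3-diamine (4 or 12) to tert-butyl acrylate 5, followed by N-acylation with 3 or N-Cbz protection; 3 comes from dihydrocaffeic acid 1.
5. No ring is formed anywhere: the only rings of the target, the two catechol benzene rings, are carried intact from 1.

Key step: step 10

Remark: the target has no stereocentre and no stereogenic double bond, so nothing stereochemical has to be set or preserved. Compounds 4 and 10 are used as the commercial free bases.

**Route**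

Step 1
Reactants: 1 3-(3,4-dihydroxyphenyl)propanoic acid
Product: 3 3-[3,4-bis(benzyloxy)phenyl]propanoic acid, via perbenzylated benzyl ester 2 (not isolated)
Conditions: BnBr (3.3 equiv), K2CO3, DMF, 60 °C; then 2 M NaOH, MeOH, 60 °C; aq. HCl work-up
Reagents that add atoms: benzyl bromide, BrCc1ccccc1; sodium hydroxide, [Na+].[OH-]
Why: Williamson O-benzylation of both phenols with concurrent benzyl ester formation, followed by saponification of that ester in the same flask, should leave only the two aryl benzyl ethers.

Step 2
Reactants: 4 benzyl (3-aminopropyl)carbamate; 5 tert-butyl acrylate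
Product: 6 tert-butyl 3-[(3-{[(benzyloxy)carbonyl]amino}propyl)amino]propanoate
Conditions: MeOH, 0 °C → rt, 4 in slight excess
Reagents that add atoms: none
Why: Aza-Michael addition of the primary amine to the acrylate should stop at the mono-adduct because the bulky tert-butyl ester and the excess of amine slow the second addition, and the carbamate N–H is not nucleophilic.

Step 3
Reactants: 6 tert-butyl 3-[(3-{[(benzyloxy)carbonyl]amino}propyl)amino]propanoate; 3 3-[3,4-bis(benzyloxy)phenyl]propanoic acid
Product: 7 tert-butyl 3-[{3-[3,4-bis(benzyloxy)phenyl]propanoyl}(3-{[(benzyloxy)carbonyl]amino}propyl)amino]propanoate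
Conditions: DIC, Oxyma, CH2Cl2–DMF, 0 °C → rt
Reagents that add atoms: none
Why: Carbodiimide/Oxyma amide coupling should acylate the only basic nitrogen, the secondary amine, since the carbamate nitrogen does not compete.

Step 4
Reactants: 7 tert-butyl 3-[{3-[3,4-bis(benzyloxy)phenyl]propanoyl}(3-{[(benzyloxy)carbonyl]amino}propyl)amino]propanoate
Product: 8 3-[{3-[3,4-bis(benzyloxy)phenyl]propanoyl}(3-{[(benzyloxy)carbonyl]amino}propyl)amino]propanoic acid
Conditions: TFA–CH2Cl2 (1:3), 0 °C → rt; co-evaporation with toluene
Reagents that add atoms: none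
Why: Acidolysis of the tert-butyl ester with loss of isobutene is standard and should leave the benzyl carbamate, the aryl benzyl ethers and the tertiary amide intact.

Step 5
Reactants: 8 3-[{3-[3,4-bis(benzyloxy)phenyl]propanoyl}(3-{[(benzyloxy)carbonyl]amino}propyl)amino]propanoic acid
Product: 9 1,3-dioxoisoindolin-2-yl 3-[{3-[3,4-bis(benzyloxy)phenyl]propanoyl}(3-{[(benzyloxy)carbonyl]amino}propyl)amino]propanoate
Conditions: N-hydroxyphthalimide, DIC, DMAP (cat.), CH2Cl2, rt
Reagents that add atoms: N-hydroxyphthalimide, ON1C(=O)c2ccccc2C1=O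
Why: Steglich-type esterification with N-hydroxyphthalimide should give the redox-active ester cleanly, because the tertiary amide cannot form a neutral oxazinone and the carbamate N–H is too remote to cyclise.

Step 6
Reactants: 3 3-[3,4-bis(benzyloxy)phenyl]propanoic acid; 10 propane-1,3-diamine
Product: 12 N-(3-aminopropyl)-3-[3,4-bis(benzyloxy)phenyl]propanamide, via acyl imidazole 11 (not isolated)
Conditions: CDI, THF, rt; then slow addition to 10 (8 equiv), THF, 0 °C
Reagents that add atoms: none
Why: Activation as the acyl imidazole and aminolysis by a large excess of the symmetrical diamine should give the mono-amide (statistical mono-acylation), the excess diamine being removed by aqueous washing.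

Step 7
Reactants: 12 N-(3-aminopropyl)-3-[3,4-bis(benzyloxy)phenyl]propanamide; 5 tert-butyl acrylate
Product: 14 tert-butyl 3-[[(benzyloxy)carbonyl](3-{3-[3,4-bis(benzyloxy)phenyl]propanamido}propyl)amino]propanoate, via secondary amine 13 (not isolated)
Conditions: MeOH, rt; evaporation; then CbzOSu, Et3N, CH2Cl2, 0 °C → rt
Reagents that add atoms: N-(benzyloxycarbonyloxy)succinimide, O=C(OCc1ccccc1)ON1C(=O)CCC1=O
Why: Aza-Michael addition of the primary amine to the acrylate followed by Cbz protection of the resulting secondary amine in the same flask should work because the amide N–H is inert to both reagents.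

Step 8
Reactants: 14 tert-butyl 3-[[(benzyloxy)carbonyl](3-{3-[3,4-bis(benzyloxy)phenyl]propanamido}propyl)amino]propanoate
Product: 15 3-[[(benzyloxy)carbonyl](3-{3-[3,4-bis(benzyloxy)phenyl]propanamido}propyl)amino]propanoic acid
Conditions: TFA–CH2Cl2 (1:3), 0 °C → rt; co-evaporation with toluene
Reagents that add atoms: none
Why: Acidolysis of the tert-butyl ester with loss of isobutene should spare the benzyl carbamate, the aryl benzyl ethers and the secondary amide.

Step 9
Reactants: 15 3-[[(benzyloxy)carbonyl](3-{3-[3,4-bis(benzyloxy)phenyl]propanamido}propyl)amino]propanoic acid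
Product: 16 1,3-dioxoisoindolin-2-yl 3-[[(benzyloxy)carbonyl](3-{3-[3,4-bis(benzyloxy)phenyl]propanamido}propyl)amino]propanoate
Conditions: N-hydroxyphthalimide, DIC, DMAP (cat.), CH2Cl2, rt
Reagents that add atoms: N-hydroxyphthalimide, ON1C(=O)c2ccccc2C1=O
Why: Steglich-type esterification with N-hydroxyphthalimide should give the second redox-active ester, the fully substituted carbamate nitrogen and the remote amide N–H being unable to attack the activated ester.

Step 10
Reactants: 9 1,3-dioxoisoindolin-2-yl 3-[{3-[3,4-bis(benzyloxy)phenyl]propanoyl}(3-{[(benzyloxy)carbonyl]amino}propyl)amino]propanoate (3 equiv); 16 1,3-dioxoisoindolin-2-yl 3-[[(benzyloxy)carbonyl](3-{3-[3,4-bis(benzyloxy)phenyl]propanamido}propyl)amino]propanoate (1 equiv)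
Product: 17 N1,N10-bis(benzyloxycarbonyl)-tetra-O-benzyl-kukoamine B
Conditions: NiCl2·6H2O (20 mol%), 2,2':6',2''-terpyridine (20 mol%), AgNO3 (0.3 equiv), NMP, undivided cell, (+)Mg/(−)RVC, constant current (ca. 2.5 F/mol of ester), rt; dilute aq. HCl work-up
Reagents that add atoms: none
Why: Low-valent Ni(terpyridine), generated at the cathode (coated in situ with silver nanoparticles from AgNO3), reduces both N-acyloxyphthalimides by single-electron transfer; each radical anion loses phthalimide anion and CO2 to give a primary N–CH2–CH2• radical, and capture of the two radicals at nickel gives a dialkylnickel species that reductively eliminates to form the C7–C8 bond, the Mg anode supplying the electrons. The closest known reaction type is the nickel-electrocatalytic doubly decarboxylative C(sp3)–C(sp3) cross-coupling of two primary alkyl redox-active esters, and the radicals here are of the same N–C–C• type as those from aspartate side-chain redox-active esters. No ring is closed and no stereocentre is formed. The selectivity needed is cross- over homo-coupling, which is secured only statistically by using 9 in threefold excess over the limiting 16; the homo-dimer of 9 is an isomer of 17 and must be separated by chromatography, the handle being the secondary amide N–H of 17 against carbamate N–H only in the dimer. Chemoselectivity rests on the reductive mode of radical generation, which should leave the four electron-rich benzyloxyarene rings, the benzyl carbamates and the N–H groups untouched, whereas an anodic Kolbe coupling of the free acids would oxidise the arenes.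

Step 11
Reactants: 17 N1,N10-bis(benzyloxycarbonyl)-tetra-O-benzyl-kukoamine B
Product: 18 kukoamine B
Conditions: H2 (1 atm), Pd(OH)2/C, THF–EtOH–H2O, rt; filtration and concentration under argon
Reagents that add atoms: none
Why: Catalytic hydrogenolysis should cleave the four benzylic C–O bonds of the aryl ethers and both benzyl carbamates (with loss of CO2) in one operation, while amides and arenes are stable to Pd/H2 at 1 atm.

**Compound list**

1 | 3-(3,4-dihydroxyphenyl)propanoic acid (dihydrocaffeic acid) | OC(=O)CCc1ccc(O)c(O)c1 | starting material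
2 | benzyl 3-[3,4-bis(benzyloxy)phenyl]propanoate | O=C(CCc1ccc(OCc2ccccc2)c(OCc2ccccc2)c1)OCc1ccccc1 | intermediate (not isolated)
3 | 3-[3,4-bis(benzyloxy)phenyl]propanoic acid | OC(=O)CCc1ccc(OCc2ccccc2)c(OCc2ccccc2)c1 | intermediate
4 | benzyl (3-aminopropyl)carbamate | NCCCNC(=O)OCc1ccccc1 | starting material
5 | tert-butyl acrylate | C=CC(=O)OC(C)(C)C | starting material
6 | tert-butyl 3-[(3-{[(benzyloxy)carbonyl]amino}propyl)amino]propanoate | CC(C)(C)OC(=O)CCNCCCNC(=O)OCc1ccccc1 | intermediate
7 | tert-butyl 3-[{3-[3,4-bis(benzyloxy)phenyl]propanoyl}(3-{[(benzyloxy)carbonyl]amino}propyl)amino]propanoate | CC(C)(C)OC(=O)CCN(CCCNC(=O)OCc1ccccc1)C(=O)CCc1ccc(OCc2ccccc2)c(OCc2ccccc2)c1 | intermediate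
8 | 3-[{3-[3,4-bis(benzyloxy)phenyl]propanoyl}(3-{[(benzyloxy)carbonyl]amino}propyl)amino]propanoic acid | OC(=O)CCN(CCCNC(=O)OCc1ccccc1)C(=O)CCc1ccc(OCc2ccccc2)c(OCc2ccccc2)c1 | intermediate
9 | 1,3-dioxoisoindolin-2-yl ester of 8 (N-acyloxyphthalimide of the N5 half) | O=C(CCN(CCCNC(=O)OCc1ccccc1)C(=O)CCc1ccc(OCc2ccccc2)c(OCc2ccccc2)c1)ON1C(=O)c2ccccc2C1=O | intermediate
10 | propane-1,3-diamine | NCCCN | starting material
11 | 3-[3,4-bis(benzyloxy)phenyl]-1-(1H-imidazol-1-yl)propan-1-one | O=C(CCc1ccc(OCc2ccccc2)c(OCc2ccccc2)c1)n1ccnc1 | intermediate (not isolated)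
12 | N-(3-aminopropyl)-3-[3,4-bis(benzyloxy)phenyl]propanamide | NCCCNC(=O)CCc1ccc(OCc2ccccc2)c(OCc2ccccc2)c1 | intermediate
13 | tert-butyl 3-[(3-{3-[3,4-bis(benzyloxy)phenyl]propanamido}propyl)amino]propanoate | CC(C)(C)OC(=O)CCNCCCNC(=O)CCc1ccc(OCc2ccccc2)c(OCc2ccccc2)c1 | intermediate (not isolated)
14 | tert-butyl 3-[[(benzyloxy)carbonyl](3-{3-[3,4-bis(benzyloxy)phenyl]propanamido}propyl)amino]propanoate | CC(C)(C)OC(=O)CCN(CCCNC(=O)CCc1ccc(OCc2ccccc2)c(OCc2ccccc2)c1)C(=O)OCc1ccccc1 | intermediate
15 | 3-[[(benzyloxy)carbonyl](3-{3-[3,4-bis(benzyloxy)phenyl]propanamido}propyl)amino]propanoic acid | OC(=O)CCN(CCCNC(=O)CCc1ccc(OCc2ccccc2)c(OCc2ccccc2)c1)C(=O)OCc1ccccc1 | intermediate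
16 | 1,3-dioxoisoindolin-2-yl ester of 15 (N-acyloxyphthalimide of the N10 half) | O=C(CCN(CCCNC(=O)CCc1ccc(OCc2ccccc2)c(OCc2ccccc2)c1)C(=O)OCc1ccccc1)ON1C(=O)c2ccccc2C1=O | intermediate
17 | N1,N10-bis(benzyloxycarbonyl)-tetra-O-benzyl-kukoamine B | O=C(NCCCN(CCCCN(CCCNC(=O)CCc1ccc(OCc2ccccc2)c(OCc2ccccc2)c1)C(=O)OCc1ccccc1)C(=O)CCc1ccc(OCc2ccccc2)c(OCc2ccccc2)c1)OCc1ccccc1 | intermediate
18 | kukoamine B | NCCCN(CCCCNCCCNC(=O)CCc1ccc(O)c(O)c1)C(=O)CCc1ccc(O)c(O)c1 | target

**Step count and risks**

Total step count: 11. Longest linear sequence: 7 steps (steps 1, 6, 7, 8, 9, 10, 11).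

Steps most likely to fail:

Step 10. Homo-coupling of the ester used in excess gives a dimer isomeric with 17 that may co-elute. The alkyl radicals may also be reduced to N-ethyl groups, and the active esters may hydrolyse before they are reduced. The fallback gives up the C–C coupling and closes the tetramethylene chain at a C–N bond by known alkylation chemistry. It sets out from 4: N-alkylation of 4 (in excess) with 2-(3-chloropropyl)-1,3-dioxolane (NaI, K2CO3, MeCN, 70 °C) should give benzyl (3-{[3-(1,3-dioxolan-2-yl)propyl]amino}propyl)carbamate F1. Acylation of F1 with 3 (DIC, Oxyma) should give benzyl (3-{N-[3-(1,3-dioxolan-2-yl)propyl]-3-[3,4-bis(benzyloxy)phenyl]propanamido}propyl)carbamate F2. Acetal hydrolysis (aq. HCl, THF) should give benzyl (3-{3-[3,4-bis(benzyloxy)phenyl]-N-(4-oxobutyl)propanamido}propyl)carbamate F3. Reductive amination of F3 with amine 12 (NaBH(OAc)3, DCE) should give N1-(benzyloxycarbonyl)-tetra-O-benzyl-kukoamine B F4, which has the full skeleton with N10 free. Hydrogenolysis of F4 under the conditions of step 11 gives the target directly, so the fallback comes back to the route at 18.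

Step 11. The liberated polyamine may poison the catalyst and leave Cbz or benzyl groups partly in place, the alcohol co-solvent may N-alkylate the amines, and the catechols may oxidise in air once free amines are present. The fallback replaces hydrogenolysis by Lewis-acid cleavage. It sets out from 17: BBr3 in CH2Cl2 (−78 → 0 °C) followed by a MeOH quench should cleave all four aryl benzyl ethers and both benzyl carbamates and give kukoamine B dihydrobromide F5 after trituration. Neutralisation with NaHCO3 (2 equiv) and desalting on a reversed phase under argon gives the free base, so the fallback comes back to the route at 18.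

Step 6. Both ends of the symmetrical diamine may be acylated, and the polar mono-amide may be lost during aqueous removal of the excess diamine. The fallback uses a differentiated diamine. It sets out from 3: coupling of 3 with tert-butyl (3-aminopropyl)carbamate (DIC, Oxyma, CH2Cl2) should give tert-butyl (3-{3-[3,4-bis(benzyloxy)phenyl]propanamido}propyl)carbamate F6. Removal of the Boc group (TFA–CH2Cl2, then aq. NaHCO3 wash) gives the free amine, so the fallback comes back to the route at 12.

**Further compounds**

F1 | step 10 | benzyl (3-{[3-(1,3-dioxolan-2-yl)propyl]amino}propyl)carbamate | O=C(NCCCNCCCC1OCCO1)OCc1ccccc1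
F2 | step 10 | benzyl (3-{N-[3-(1,3-dioxolan-2-yl)propyl]-3-[3,4-bis(benzyloxy)phenyl]propanamido}propyl)carbamate | O=C(NCCCN(CCCC1OCCO1)C(=O)CCc1ccc(OCc2ccccc2)c(OCc2ccccc2)c1)OCc1ccccc1
F3 | step 10 | benzyl (3-{3-[3,4-bis(benzyloxy)phenyl]-N-(4-oxobutyl)propanamido}propyl)carbamate | O=CCCCN(CCCNC(=O)OCc1ccccc1)C(=O)CCc1ccc(OCc2ccccc2)c(OCc2ccccc2)c1
F4 | step 10 | N1-(benzyloxycarbonyl)-tetra-O-benzyl-kukoamine B | O=C(NCCCN(CCCCNCCCNC(=O)CCc1ccc(OCc2ccccc2)c(OCc2ccccc2)c1)C(=O)CCc1ccc(OCc2ccccc2)c(OCc2ccccc2)c1)OCc1ccccc1
F5 | step 11 | kukoamine B dihydrobromide | NCCCN(CCCCNCCCNC(=O)CCc1ccc(O)c(O)c1)C(=O)CCc1ccc(O)c(O)c1.Br.Br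
F6 | step 6 | tert-butyl (3-{3-[3,4-bis(benzyloxy)phenyl]propanamido}propyl)carbamate | CC(C)(C)OC(=O)NCCCNC(=O)CCc1ccc(OCc2ccccc2)c(OCc2ccccc2)c1
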